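All runs were generated by integration for substances that don't exist.

You cannot read how substrate divides from a late sample: in the south-west run target falls from 43% at 2.00 h to 21% at 12.0 h, so what stands there is not what was first made.

| flask | substrate | partner | remark | time |
|---|---|---|---|---|
| south-west | 40 mM | 2.5 equiv | run made earlier |  |
| north | 40 mM | 1.7 equiv | run made earlier |  |
| north-west | 40 mM | 3.8 equiv | run made earlier |  |
| east | 20 mM | 2.5 equiv | run made earlier |  |
| amber | 40 mM | 2.50 equiv | a single well-mixed tank run continuously and read at steady state, 20 h in it on average |  |
| grey | 40 mM | 2.50 equiv | a closed flask charged with all of it at once and left for 20 h | 20 h |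
| violet | 40 mM | 2.50 equiv | plug flow through a tube for 20 h, no back-mixing | 20 h |
| red | 40 mM | 2.50 equiv (fed, over 20.0 h) | a stirred flask in which partner is dosed at a steady rate over 20.0 h without added volume, worked up at 20 h | 20 h |

| run | time / h | target / % | side product / % |
|---|---|---|---|
| south-west | 1.00 | 37 | 27 |
| south-west | 2.00 | 43 | 35 |
| south-west | 3.00 | 41 | 44 |
| south-west | 6.00 | 27 | 49 |
| south-west | 12.0 | 21 | 66 |
| north | 1.00 | 35 | 18 |
| north | 2.00 | 39 | 24 |
| north | 3.00 | 34 | 25 |
| north | 6.00 | 31 | 36 |
| north | 12.0 | 26 | 48 |
| north-west | 1.00 | 41 | 46 |
| north-west | 2.00 | 37 | 54 |
| north-west | 3.00 | 31 | 59 |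
| north-west | 6.00 | 24 | 73 |
| north-west | 12.0 | 7 | 88 |
| east | 1.00 | 35 | 13 |
| east | 2.00 | 39 | 15 |
| east | 3.00 | 39 | 21 |
| east | 6.00 | 34 | 32 |
| east | 12.0 | 27 | 45 |

(standard deviation of a reading: 2 percentage points)

- the stated concentrations are those of everything mixed, before any reaction; amounts are the same in each set-up
- the earlier runs were read with a standard deviation of 2 percentage points
- steps thought possible: substrate + 2 partner -> side product; substrate + partner <-> target
- the feed brings no volume worth counting
- the earlier runs were made in a closed, stirred flask

* the set-up with the highest share of target in all that became target or side product, at the outlet or at the end ("none" if the first two lie within 2 percentage points) (amber / grey / violet / red / none)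
* share of target in all that became target or side product, at the outlet or at the end, amber
* share of target in all that became target or side product, at the outlet or at the end, grey
* share of target in all that became target or side product, at the outlet or at the end, violet
* share of target in all that became target or side product, at the outlet or at the end, red

1. Take the earliest readings, at 1.00 h. Side product over target is 0.371 in the east run, with 50.0 mM of partner charged, and 1.12 in the north-west run, with 152 mM. Side product takes two partner and target one, so divide that ratio by charged c(partner). Call the result the split, a selectivity factor per mM of partner. As a reading, averaged over the four runs, it is 0.00742 mM⁻¹.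

2. Suppose target never ran back in grey. Each substrate then uses about 1.5 partner, so c(partner) averages 70.0 mM, and the share of target is 65.8%.

3. The south-west run has grey's recipe, yet at 12.0 h its share is only 24.1%. Target is therefore a store, and step 2 is my weak link.

4. So I extrapolate instead. What is not yet side product falls from 51.0% at 6.00 h to 34.0% at 12.0 h, which is 0.0676 h⁻¹. At 20 h that leaves 19.8%. If target keeps its part of this, it stands at 12.2%, and my share for grey is 13.2%. Violet, without back-mixing, repeats grey.

5. Side product over target is the split times c(partner), so that ratio falls as c(partner) falls. Red doses only 5.00 mM h⁻¹, so I rank red above amber, and amber above grey.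

The forecast, higher than my grey, gave amber 31%, grey 17%, violet 17% and red 44%, best red: “Red is best”.

The simulation gives amber 25.9%, grey 13.1%, violet 13.1% and red 38.4%, so red leads.

    substrate + 2 partner → side product (k = 82.0 L² mol⁻² h⁻¹)
    substrate + partner ⇌ target (K = 28.0 L mol⁻¹, k = 11.6 L mol⁻¹ h⁻¹)

The back run from target to substrate and partner is the main reason for violet's low share: with it removed, violet gives 66.4% instead of 13.1%, which is where step 2 stood at 65.8%. The split therefore describes what is freshly made, and the end ratio also carries what ran back. Take violet with 10 mM of substrate: at 20.0 h partner stands at 16.4 mM, so the split gives 0.122, yet side product over target stands at 1.45, a share of 40.8%.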